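**Plan**

- Numbering: ring A = C1 (methyl-bearing fusion carbon), C2 (OAc), C3, C4 (isopropyl carbinol), C5 (fusion CH); ring B = C1, C5, C6 (veratroyloxy), C7, C8/C9 (epoxide), C10; β is the face of the C1 methyl group.
- Retrosynthesis: the C6 and C2 esters and the epoxide oxygen come off first; ring A is then opened at C3–C4 (aldol) and C2–C3 (methyl addition to a C2 carboxyl group).
- Feature used: quaternary C1 lies across C10 from the C8=C9 unit inside ring B and carries C2 at the carboxyl level. Cutting C1–C10 and joining C8 to the C2 oxygen ([3,3] in reverse) turns ring B into a 7-methyl-7-vinyl ε-lactone.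
- The lactone comes from a cyclohexanone (C2, C1, C5, C6, C7, C8) by Baeyer–Villiger insertion at C8. Forward order: six-membered ring, lactone, ring B by the sigmatropic step, ring A by aldol, epoxide last.
- Stereochemistry: one CBS reduction gives a temporary C2 carbinol that steers C8 (vinyl addition) and C5 (aldol); a bulky hydride sets C6 cis to both; C8 is transferred to C1 in the [3,3] shift; C4, C2 and the epoxide follow from the trans-fused bicycle.

Key step: step 15

Remark: the C4 carbinol made in step 6 is drawn as its anti (1S) epimer; step 18 oxidises it, so a minor C4 epimer converges on the same diketone.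

**Route**

Step 1
Reactants: 1 1,4-dioxaspiro[4.5]dec-6-en-8-one
Product: 2 (8R)-1,4-dioxaspiro[4.5]dec-6-en-8-ol
Conditions: (S)-2-methyl-CBS-oxazaborolidine (10 mol %), BH3·SMe2, THF, −20 °C; aqueous work-up
Reagents that add atoms: none
Why: Corey–Bakshi–Shibata reduction of a cyclic enone, in which the alkene arm acts as the large group, so the (S)-catalyst should deliver hydride to give the (R)-allylic alcohol, the only stereocenter set by a chiral reagent.

Step 2
Reactants: 2 (8R)-1,4-dioxaspiro[4.5]dec-6-en-8-ol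
Product: 3 (8R)-8-[(4-methoxybenzyl)oxy]-1,4-dioxaspiro[4.5]dec-6-ene
Conditions: NaH, 4-methoxybenzyl chloride, DMF, 0 °C → rt
Reagents that add atoms: 4-methoxybenzyl chloride, COc1ccc(CCl)cc1
Why: Williamson etherification of the alkoxide gives an ether that can later be removed oxidatively without touching silyl ethers.

Step 3
Reactants: 3 (8R)-8-[(4-methoxybenzyl)oxy]-1,4-dioxaspiro[4.5]dec-6-ene
Product: 4 (4R)-4-[(4-methoxybenzyl)oxy]cyclohex-2-en-1-one
Conditions: PPTS (cat.), acetone/H2O, 50 °C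
Reagents that add atoms: water, O
Why: Acid-catalysed ketal hydrolysis unmasks the enone under conditions mild enough to leave the allylic ether stereocenter alone.

Step 4
Reactants: 4 (4R)-4-[(4-methoxybenzyl)oxy]cyclohex-2-en-1-one
Product: 6 (4R)-4-[(4-methoxybenzyl)oxy]-3-methylcyclohex-2-en-1-one, via trimethylsilyl enol ether 5 (not isolated)
Conditions: MeMgBr, CuBr·SMe2 (cat.), TMSCl, THF, −78 °C; solvent exchange; Pd(OAc)2 (1 equiv), MeCN, rt
Reagents that add atoms: methylmagnesium bromide, C[Mg]Br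
Why: Copper-catalysed conjugate addition with silyl trapping followed by Saegusa–Ito dehydrogenation of the regiodefined silyl enol ether returns the enone with the future C8 methyl in place, the center made in the first stage being erased in the second.

Step 5
Reactants: 6 (4R)-4-[(4-methoxybenzyl)oxy]-3-methylcyclohex-2-en-1-one
Product: 8 (3S,4R)-3-ethenyl-4-[(4-methoxybenzyl)oxy]-3-methylcyclohexan-1-one, via trimethylsilyl enol ether 7 (not isolated)
Conditions: CH2=CHMgBr, CuBr·SMe2 (cat.), TMSCl, THF, −78 → −40 °C; then 1 M HCl, 0 °C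
Reagents that add atoms: vinylmagnesium bromide, C=C[Mg]Br
Why: Copper-catalysed, TMSCl-accelerated conjugate addition to a β,β-disubstituted enone, in which the vinyl group enters by axial attack anti to the adjacent pseudoaxial C2 ether and so sets quaternary C8 with vinyl trans to the C2 oxygen.

Step 6
Reactants: 8 (3S,4R)-3-ethenyl-4-[(4-methoxybenzyl)oxy]-3-methylcyclohexan-1-one, 9 2-methylpropanal
Product: 10 (2S,4R,5S)-5-ethenyl-2-[(1S)-1-hydroxy-2-methylpropyl]-4-[(4-methoxybenzyl)oxy]-5-methylcyclohexan-1-one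
Conditions: LiN(iPr)2, THF, −78 °C; 9, −78 °C; AcOH quench at −78 °C
Reagents that add atoms: none
Why: Kinetic deprotonation at the α-methylene remote from the quaternary carbon and aldol addition through a Zimmerman–Traxler chair, with axial attack on the face opposite the 1,3-related C2 ether, should place the C5 side chain cis to the C8 vinyl group and give the anti C4 carbinol, which is temporary.

Step 7
Reactants: 10 (2S,4R,5S)-5-ethenyl-2-[(1S)-1-hydroxy-2-methylpropyl]-4-[(4-methoxybenzyl)oxy]-5-methylcyclohexan-1-one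
Product: 11 (2S,4R,5S)-5-ethenyl-4-[(4-methoxybenzyl)oxy]-5-methyl-2-[(1S)-2-methyl-1-(triethylsilyloxy)propyl]cyclohexan-1-one
Conditions: TESOTf, 2,6-lutidine, CH2Cl2, −78 °C
Reagents that add atoms: triethylsilyl trifluoromethanesulfonate, CC[Si](CC)(CC)OS(=O)(=O)C(F)(F)F
Why: Silyl triflate silylation under non-basic conditions protects the aldol hydroxyl without retro-aldol or C5 epimerisation, and the silylated carbinol serves as the masked C4 ketone because a cyclic ketal of so hindered a ketone would be hard to form.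

Step 8
Reactants: 11 (2S,4R,5S)-5-ethenyl-4-[(4-methoxybenzyl)oxy]-5-methyl-2-[(1S)-2-methyl-1-(triethylsilyloxy)propyl]cyclohexan-1-one
Product: 12 (1S,2R,4R,5S)-5-ethenyl-4-[(4-methoxybenzyl)oxy]-5-methyl-2-[(1S)-2-methyl-1-(triethylsilyloxy)propyl]cyclohexan-1-ol
Conditions: LiBH(s-Bu)3 (L-Selectride), THF, −78 °C; then H2O
Reagents that add atoms: none
Why: Bulky trialkylborohydride reduction, in which the side chain sits equatorial and the C8 vinyl group axial so that only equatorial attack is open, should give the axial C6 alcohol cis to both the C5 side chain and the vinyl group.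

Step 9
Reactants: 12 (1S,2R,4R,5S)-5-ethenyl-4-[(4-methoxybenzyl)oxy]-5-methyl-2-[(1S)-2-methyl-1-(triethylsilyloxy)propyl]cyclohexan-1-ol
Product: 13 tert-butyl{[(1S,2R,4R,5S)-5-ethenyl-4-[(4-methoxybenzyl)oxy]-5-methyl-2-[(1S)-2-methyl-1-(triethylsilyloxy)propyl]cyclohexyl]oxy}dimethylsilane
Conditions: TBSOTf, 2,6-lutidine, CH2Cl2, 0 °C → rt
Reagents that add atoms: tert-butyldimethylsilyl trifluoromethanesulfonate, CC(C)(C)[Si](C)(C)OS(=O)(=O)C(F)(F)F
Why: Silyl triflate silylation reaches even a hindered axial secondary alcohol, and the tert-butyldimethylsilyl ether outlasts the triethylsilyl ether under mild acid later on.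

Step 10
Reactants: 13 tert-butyl{[(1S,2R,4R,5S)-5-ethenyl-4-[(4-methoxybenzyl)oxy]-5-methyl-2-[(1S)-2-methyl-1-(triethylsilyloxy)propyl]cyclohexyl]oxy}dimethylsilane
Product: 14 (1R,2S,4S,5R)-4-[(tert-butyldimethylsilyl)oxy]-2-ethenyl-2-methyl-5-[(1S)-2-methyl-1-(triethylsilyloxy)propyl]cyclohexan-1-ol
Conditions: DDQ, CH2Cl2/pH 7 buffer, 0 °C
Reagents that add atoms: none
Why: Oxidative cleavage of the 4-methoxybenzyl ether by DDQ (hydride abstraction, then hydrolysis of the oxocarbenium ion) is orthogonal to both silyl ethers and to the vinyl group.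

Step 11
Reactants: 14 (1R,2S,4S,5R)-4-[(tert-butyldimethylsilyl)oxy]-2-ethenyl-2-methyl-5-[(1S)-2-methyl-1-(triethylsilyloxy)propyl]cyclohexan-1-ol
Product: 15 (2S,4S,5R)-4-[(tert-butyldimethylsilyl)oxy]-2-ethenyl-2-methyl-5-[(1S)-2-methyl-1-(triethylsilyloxy)propyl]cyclohexan-1-one
Conditions: Dess–Martin periodinane, pyridine, CH2Cl2, rt
Reagents that add atoms: none
Why: Dess–Martin oxidation removes the temporary C2 stereocenter after it has controlled C8 and C5 and places the carbonyl next to the quaternary carbon.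

Step 12
Reactants: 15 (2S,4S,5R)-4-[(tert-butyldimethylsilyl)oxy]-2-ethenyl-2-methyl-5-[(1S)-2-methyl-1-(triethylsilyloxy)propyl]cyclohexan-1-one
Product: 16 (4R,5S,7S)-5-[(tert-butyldimethylsilyl)oxy]-7-ethenyl-7-methyl-4-[(1S)-2-methyl-1-(triethylsilyloxy)propyl]oxepan-2-one
Conditions: mCPBA, CH2Cl2, 0 °C → rt
Reagents that add atoms: 3-chloroperoxybenzoic acid, OOC(=O)c1cccc(Cl)c1
Why: Baeyer–Villiger oxidation, in which the quaternary allylic C8 migrates in preference to the methylene carbon and with retention, inserts the ring oxygen between C2 and C8 and keeps the C8 configuration, a monosubstituted alkene being a poor substrate for the peracid.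

Step 13
Reactants: 16 (4R,5S,7S)-5-[(tert-butyldimethylsilyl)oxy]-7-ethenyl-7-methyl-4-[(1S)-2-methyl-1-(triethylsilyloxy)propyl]oxepan-2-one
Product: 17 (3R,4R,5S,7S)-5-[(tert-butyldimethylsilyl)oxy]-7-ethenyl-3,7-dimethyl-4-[(1S)-2-methyl-1-(triethylsilyloxy)propyl]oxepan-2-one
Conditions: LiN(iPr)2, THF, −78 °C; MeI, −78 → −40 °C
Reagents that add atoms: iodomethane, CI
Why: Alkylation of the lactone lithium enolate at C1, the only enolisable position, installs the C1 methyl group, whose configuration (drawn trans to the C5 side chain) is irrelevant because C1 becomes sp2 in step 14.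

Step 14
Reactants: 17 (3R,4R,5S,7S)-5-[(tert-butyldimethylsilyl)oxy]-7-ethenyl-3,7-dimethyl-4-[(1S)-2-methyl-1-(triethylsilyloxy)propyl]oxepan-2-one
Product: 18 tert-butyl{[(2S,4S,5R)-2-ethenyl-2,6-dimethyl-5-[(1S)-2-methyl-1-(triethylsilyloxy)propyl]-7-(trimethylsilyloxy)-2,3,4,5-tetrahydrooxepin-4-yl]oxy}dimethylsilane
Conditions: LiN(iPr)2, TMSCl/Et3N, THF, −78 °C → rt; pentane, filtration, concentration
Reagents that add atoms: chlorotrimethylsilane, C[Si](C)(C)Cl
Why: O-Silylation of the lactone enolate with in situ quench gives the cyclic silyl ketene acetal, whose enol ether geometry is fixed by the ring.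

Step 15
Reactants: 18 tert-butyl{[(2S,4S,5R)-2-ethenyl-2,6-dimethyl-5-[(1S)-2-methyl-1-(triethylsilyloxy)propyl]-7-(trimethylsilyloxy)-2,3,4,5-tetrahydrooxepin-4-yl]oxy}dimethylsilane
Product: 20 (1S,6S,7R)-6-[(tert-butyldimethylsilyl)oxy]-1,4-dimethyl-7-[(1S)-2-methyl-1-(triethylsilyloxy)propyl]cyclohept-3-ene-1-carboxylic acid, via trimethylsilyl ester 19 (not isolated)
Conditions: toluene, 110 °C, sealed tube; then THF/H2O, rt
Reagents that add atoms: none
Why: Heating sends the cyclic silyl ketene acetal through a concerted suprafacial [3,3] shift in which the terminal vinyl carbon C10 bonds to C1 while the C8–O bond breaks, the seven-membered ring forcing a boat-like six-atom array; this is the Ireland–Claisen rearrangement of a lactone silyl ketene acetal, the known carbocyclisation of vinyl lactones. Ring B closes in this pericyclic step as a seven-membered carbocycle spanned by the C5–C6–C7 tether, and the new C8=C9 alkene is necessarily cis in the ring. The only new stereocenter, quaternary C1, is set by the C8 center, because the vinyl group can reach only the face of the ketene acetal on which it is held, and C8 itself becomes sp2 so its chirality is fully transferred. The step needs the right C1 face relative to C5 and C6, and this is secured by the all-cis arrangement of vinyl group, C5 side chain and C6 silyloxy group built in steps 5 to 8, which places the new carboxyl group trans to the C5 side chain (the later trans ring fusion). It also needs the ketene acetal to survive until it rearranges, hence the aprotic medium and hydrolysis of the silyl ester only on work-up. Both silyl ethers should be inert at this temperature.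

Step 16
Reactants: 20 (1S,6S,7R)-6-[(tert-butyldimethylsilyl)oxy]-1,4-dimethyl-7-[(1S)-2-methyl-1-(triethylsilyloxy)propyl]cyclohept-3-ene-1-carboxylic acid
Product: 21 1-[(1S,6S,7R)-6-[(tert-butyldimethylsilyl)oxy]-1,4-dimethyl-7-[(1S)-2-methyl-1-(triethylsilyloxy)propyl]cyclohept-3-en-1-yl]ethan-1-one
Conditions: MeLi (excess), Et2O, 0 °C → rt; inverse quench into ice-water
Reagents that add atoms: methyllithium, [Li]C
Why: Addition of MeLi to the lithium carboxylate gives a dilithio gem-diolate that collapses to the methyl ketone only on hydrolysis (ketone synthesis from a carboxylic acid), which adds C3 without over-addition.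

Step 17
Reactants: 21 1-[(1S,6S,7R)-6-[(tert-butyldimethylsilyl)oxy]-1,4-dimethyl-7-[(1S)-2-methyl-1-(triethylsilyloxy)propyl]cyclohept-3-en-1-yl]ethan-1-one
Product: 22 1-[(1S,6S,7S)-6-[(tert-butyldimethylsilyl)oxy]-7-[(1S)-1-hydroxy-2-methylpropyl]-1,4-dimethylcyclohept-3-en-1-yl]ethan-1-one
Conditions: AcOH/THF/H2O (3:1:1), rt
Reagents that add atoms: none
Why: Selective acid hydrolysis cleaves the triethylsilyl ether in the presence of the more robust tert-butyldimethylsilyl ether, and the aqueous medium avoids a mixed methyl ketal with the C2 ketone.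

Step 18
Reactants: 22 1-[(1S,6S,7S)-6-[(tert-butyldimethylsilyl)oxy]-7-[(1S)-1-hydroxy-2-methylpropyl]-1,4-dimethylcyclohept-3-en-1-yl]ethan-1-one
Product: 23 1-[(1S,6S,7R)-6-[(tert-butyldimethylsilyl)oxy]-1,4-dimethyl-7-(2-methylpropanoyl)cyclohept-3-en-1-yl]ethan-1-one
Conditions: Dess–Martin periodinane, pyridine, CH2Cl2, rt
Reagents that add atoms: none
Why: Dess–Martin oxidation of the C4 carbinol (through the open form of any hemiketal) gives the 1,4-diketone and erases the temporary C4 center.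

Step 19
Reactants: 23 1-[(1S,6S,7R)-6-[(tert-butyldimethylsilyl)oxy]-1,4-dimethyl-7-(2-methylpropanoyl)cyclohept-3-en-1-yl]ethan-1-one
Product: 24 (3S,3aR,4S,8aS)-4-[(tert-butyldimethylsilyl)oxy]-3-hydroxy-6,8a-dimethyl-3-(propan-2-yl)-3,3a,4,5,8,8a-hexahydroazulen-1(2H)-one
Conditions: LiN(iPr)2, THF, −78 → −40 °C; AcOH quench at −78 °C
Reagents that add atoms: none
Why: Intramolecular aldol addition (5-enolendo-exo-trig) of the kinetic methyl ketone enolate to the C4 ketone, with the isopropyl group on the α face away from the β C1 methyl and the β C6 silyloxy group, should close ring A trans-fused and give the β hydroxyl at C4.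

Step 20
Reactants: 24 (3S,3aR,4S,8aS)-4-[(tert-butyldimethylsilyl)oxy]-3-hydroxy-6,8a-dimethyl-3-(propan-2-yl)-3,3a,4,5,8,8a-hexahydroazulen-1(2H)-one
Product: 25 (1S,3S,3aR,4S,8aS)-4-[(tert-butyldimethylsilyl)oxy]-6,8a-dimethyl-3-(propan-2-yl)-1,2,3,3a,4,5,8,8a-octahydroazulene-1,3-diol
Conditions: NaBH4, MeOH, −20 °C
Reagents that add atoms: none
Why: Borohydride reduction of the cyclopentanone from the face opposite the adjacent angular C1 methyl group should give the C2 alcohol cis to that methyl (β), as is usual for trans-fused ketones next to an angular methyl group.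

Step 21
Reactants: 25 (1S,3S,3aR,4S,8aS)-4-[(tert-butyldimethylsilyl)oxy]-6,8a-dimethyl-3-(propan-2-yl)-1,2,3,3a,4,5,8,8a-octahydroazulene-1,3-diol
Product: 26 (1S,3S,3aR,4S,8aS)-4-[(tert-butyldimethylsilyl)oxy]-3-hydroxy-6,8a-dimethyl-3-(propan-2-yl)-1,2,3,3a,4,5,8,8a-octahydroazulen-1-yl acetate
Conditions: Ac2O, pyridine, DMAP (cat.), CH2Cl2, rt
Reagents that add atoms: acetic anhydride, CC(=O)OC(C)=O
Why: DMAP-catalysed acetylation discriminates the secondary C2 alcohol from the tertiary C4 alcohol.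

Step 22
Reactants: 26 (1S,3S,3aR,4S,8aS)-4-[(tert-butyldimethylsilyl)oxy]-3-hydroxy-6,8a-dimethyl-3-(propan-2-yl)-1,2,3,3a,4,5,8,8a-octahydroazulen-1-yl acetate
Product: 27 (1S,3S,3aR,4S,8aS)-3,4-dihydroxy-6,8a-dimethyl-3-(propan-2-yl)-1,2,3,3a,4,5,8,8a-octahydroazulen-1-yl acetate
Conditions: HF·pyridine, pyridine, THF, 0 °C → rt
Reagents that add atoms: none
Why: Fluoride desilylation under buffered, mildly acidic conditions frees the C6 hydroxyl without the acetyl migration that a basic fluoride source could cause.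

Step 23
Reactants: 27 (1S,3S,3aR,4S,8aS)-3,4-dihydroxy-6,8a-dimethyl-3-(propan-2-yl)-1,2,3,3a,4,5,8,8a-octahydroazulen-1-yl acetate
Product: 28 (1S,2S,4S,5R,6S,8R,9S)-2-acetoxy-8,9-epoxy bicycle with free C4 and C6 hydroxyls (the target without its veratroyl group; numbering of the plan)
Conditions: VO(acac)2 (cat.), t-BuOOH, CH2Cl2, 0 °C → rt
Reagents that add atoms: tert-butyl hydroperoxide, CC(C)(C)OO
Why: Hydroxyl-directed epoxidation, in which the homoallylic C6 alkoxide binds the vanadium peroxide and delivers oxygen to the β face of C8=C9, sets C8 and C9 syn to the C6 oxygen.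

Step 24
Reactants: 28 (1S,2S,4S,5R,6S,8R,9S)-2-acetoxy-8,9-epoxy bicycle with free C4 and C6 hydroxyls, 29 3,4-dimethoxybenzoyl chloride
Product: 30 CNP0330776.1, the (1S,2S,4S,5R,6S,8R,9S)-2-acetoxy-8,9-epoxy-4-hydroxy bicycle carrying the 3,4-dimethoxybenzoate at C6
Conditions: Et3N, DMAP (cat.), CH2Cl2, rt
Reagents that add atoms: none
Why: DMAP-catalysed acylation with the acid chloride esterifies the secondary C6 alcohol and leaves the tertiary C4 alcohol and the epoxide untouched.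

**Compound list**

1 | 1,4-dioxaspiro[4.5]dec-6-en-8-one | O=C1C=CC2(CC1)OCCO2 | starting material
2 | (8R)-1,4-dioxaspiro[4.5]dec-6-en-8-ol | O[C@H]1C=CC2(CC1)OCCO2 | intermediate
3 | (8R)-8-[(4-methoxybenzyl)oxy]-1,4-dioxaspiro[4.5]dec-6-ene | COc1ccc(CO[C@H]2C=CC3(CC2)OCCO3)cc1 | intermediate
4 | (4R)-4-[(4-methoxybenzyl)oxy]cyclohex-2-en-1-one | COc1ccc(CO[C@H]2C=CC(=O)CC2)cc1 | intermediate
5 | trimethyl{[(3R,4R)-4-[(4-methoxybenzyl)oxy]-3-methylcyclohex-1-en-1-yl]oxy}silane | COc1ccc(CO[C@@H]2CCC(O[Si](C)(C)C)=C[C@H]2C)cc1 | intermediate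
6 | (4R)-4-[(4-methoxybenzyl)oxy]-3-methylcyclohex-2-en-1-one | COc1ccc(CO[C@@H]2CCC(=O)C=C2C)cc1 | intermediate
7 | trimethyl{[(3R,4R)-3-ethenyl-4-[(4-methoxybenzyl)oxy]-3-methylcyclohex-1-en-1-yl]oxy}silane | C[Si](C)(C)OC1=C[C@@](C)(C=C)[C@H](OCc2ccc(OC)cc2)CC1 | intermediate
8 | (3S,4R)-3-ethenyl-4-[(4-methoxybenzyl)oxy]-3-methylcyclohexan-1-one | O=C1C[C@@](C)(C=C)[C@H](OCc2ccc(OC)cc2)CC1 | intermediate
9 | 2-methylpropanal | CC(C)C=O | starting material
10 | (2S,4R,5S)-5-ethenyl-2-[(1S)-1-hydroxy-2-methylpropyl]-4-[(4-methoxybenzyl)oxy]-5-methylcyclohexan-1-one | O=C1C[C@@](C)(C=C)[C@H](OCc2ccc(OC)cc2)C[C@H]1[C@@H](O)C(C)C | intermediate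
11 | (2S,4R,5S)-5-ethenyl-4-[(4-methoxybenzyl)oxy]-5-methyl-2-[(1S)-2-methyl-1-(triethylsilyloxy)propyl]cyclohexan-1-one | O=C1C[C@@](C)(C=C)[C@H](OCc2ccc(OC)cc2)C[C@H]1[C@@H](O[Si](CC)(CC)CC)C(C)C | intermediate
12 | (1S,2R,4R,5S)-5-ethenyl-4-[(4-methoxybenzyl)oxy]-5-methyl-2-[(1S)-2-methyl-1-(triethylsilyloxy)propyl]cyclohexan-1-ol | O[C@H]1C[C@@](C)(C=C)[C@H](OCc2ccc(OC)cc2)C[C@H]1[C@@H](O[Si](CC)(CC)CC)C(C)C | intermediate
13 | tert-butyl{[(1S,2R,4R,5S)-5-ethenyl-4-[(4-methoxybenzyl)oxy]-5-methyl-2-[(1S)-2-methyl-1-(triethylsilyloxy)propyl]cyclohexyl]oxy}dimethylsilane | CC(C)(C)[Si](C)(C)O[C@H]1C[C@@](C)(C=C)[C@H](OCc2ccc(OC)cc2)C[C@H]1[C@@H](O[Si](CC)(CC)CC)C(C)C | intermediate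
14 | (1R,2S,4S,5R)-4-[(tert-butyldimethylsilyl)oxy]-2-ethenyl-2-methyl-5-[(1S)-2-methyl-1-(triethylsilyloxy)propyl]cyclohexan-1-ol | CC(C)(C)[Si](C)(C)O[C@H]1C[C@@](C)(C=C)[C@H](O)C[C@H]1[C@@H](O[Si](CC)(CC)CC)C(C)C | intermediate
15 | (2S,4S,5R)-4-[(tert-butyldimethylsilyl)oxy]-2-ethenyl-2-methyl-5-[(1S)-2-methyl-1-(triethylsilyloxy)propyl]cyclohexan-1-one | CC(C)(C)[Si](C)(C)O[C@H]1C[C@@](C)(C=C)C(=O)C[C@H]1[C@@H](O[Si](CC)(CC)CC)C(C)C | intermediate
16 | (4R,5S,7S)-5-[(tert-butyldimethylsilyl)oxy]-7-ethenyl-7-methyl-4-[(1S)-2-methyl-1-(triethylsilyloxy)propyl]oxepan-2-one | O=C1C[C@@H]([C@@H](O[Si](CC)(CC)CC)C(C)C)[C@@H](O[Si](C)(C)C(C)(C)C)C[C@@](C)(C=C)O1 | intermediate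
17 | (3R,4R,5S,7S)-5-[(tert-butyldimethylsilyl)oxy]-7-ethenyl-3,7-dimethyl-4-[(1S)-2-methyl-1-(triethylsilyloxy)propyl]oxepan-2-one | O=C1[C@H](C)[C@@H]([C@@H](O[Si](CC)(CC)CC)C(C)C)[C@@H](O[Si](C)(C)C(C)(C)C)C[C@@](C)(C=C)O1 | intermediate
18 | tert-butyl{[(2S,4S,5R)-2-ethenyl-2,6-dimethyl-5-[(1S)-2-methyl-1-(triethylsilyloxy)propyl]-7-(trimethylsilyloxy)-2,3,4,5-tetrahydrooxepin-4-yl]oxy}dimethylsilane | C[Si](C)(C)OC1=C(C)[C@@H]([C@@H](O[Si](CC)(CC)CC)C(C)C)[C@@H](O[Si](C)(C)C(C)(C)C)C[C@@](C)(C=C)O1 | intermediate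
19 | trimethylsilyl (1S,6S,7R)-6-[(tert-butyldimethylsilyl)oxy]-1,4-dimethyl-7-[(1S)-2-methyl-1-(triethylsilyloxy)propyl]cyclohept-3-ene-1-carboxylate | CC(C)(C)[Si](C)(C)O[C@H]1CC(C)=CC[C@](C)(C(=O)O[Si](C)(C)C)[C@H]1[C@@H](O[Si](CC)(CC)CC)C(C)C | intermediate
20 | (1S,6S,7R)-6-[(tert-butyldimethylsilyl)oxy]-1,4-dimethyl-7-[(1S)-2-methyl-1-(triethylsilyloxy)propyl]cyclohept-3-ene-1-carboxylic acid | CC(C)(C)[Si](C)(C)O[C@H]1CC(C)=CC[C@](C)(C(=O)O)[C@H]1[C@@H](O[Si](CC)(CC)CC)C(C)C | intermediate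
21 | 1-[(1S,6S,7R)-6-[(tert-butyldimethylsilyl)oxy]-1,4-dimethyl-7-[(1S)-2-methyl-1-(triethylsilyloxy)propyl]cyclohept-3-en-1-yl]ethan-1-one | CC(C)(C)[Si](C)(C)O[C@H]1CC(C)=CC[C@](C)(C(C)=O)[C@H]1[C@@H](O[Si](CC)(CC)CC)C(C)C | intermediate
22 | 1-[(1S,6S,7S)-6-[(tert-butyldimethylsilyl)oxy]-7-[(1S)-1-hydroxy-2-methylpropyl]-1,4-dimethylcyclohept-3-en-1-yl]ethan-1-one | CC(C)(C)[Si](C)(C)O[C@H]1CC(C)=CC[C@](C)(C(C)=O)[C@H]1[C@@H](O)C(C)C | intermediate
23 | 1-[(1S,6S,7R)-6-[(tert-butyldimethylsilyl)oxy]-1,4-dimethyl-7-(2-methylpropanoyl)cyclohept-3-en-1-yl]ethan-1-one | CC(C)(C)[Si](C)(C)O[C@H]1CC(C)=CC[C@](C)(C(C)=O)[C@H]1C(=O)C(C)C | intermediate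
24 | (3S,3aR,4S,8aS)-4-[(tert-butyldimethylsilyl)oxy]-3-hydroxy-6,8a-dimethyl-3-(propan-2-yl)-3,3a,4,5,8,8a-hexahydroazulen-1(2H)-one | CC(C)(C)[Si](C)(C)O[C@H]1CC(C)=CC[C@]2(C)C(=O)C[C@](O)(C(C)C)[C@@H]12 | intermediate
25 | (1S,3S,3aR,4S,8aS)-4-[(tert-butyldimethylsilyl)oxy]-6,8a-dimethyl-3-(propan-2-yl)-1,2,3,3a,4,5,8,8a-octahydroazulene-1,3-diol | CC(C)(C)[Si](C)(C)O[C@H]1CC(C)=CC[C@]2(C)[C@@H](O)C[C@](O)(C(C)C)[C@@H]12 | intermediate
26 | (1S,3S,3aR,4S,8aS)-4-[(tert-butyldimethylsilyl)oxy]-3-hydroxy-6,8a-dimethyl-3-(propan-2-yl)-1,2,3,3a,4,5,8,8a-octahydroazulen-1-yl acetate | CC(C)(C)[Si](C)(C)O[C@H]1CC(C)=CC[C@]2(C)[C@@H](OC(C)=O)C[C@](O)(C(C)C)[C@@H]12 | intermediate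
27 | (1S,3S,3aR,4S,8aS)-3,4-dihydroxy-6,8a-dimethyl-3-(propan-2-yl)-1,2,3,3a,4,5,8,8a-octahydroazulen-1-yl acetate | O[C@H]1CC(C)=CC[C@]2(C)[C@@H](OC(C)=O)C[C@](O)(C(C)C)[C@@H]12 | intermediate
28 | (1S,2S,4S,5R,6S,8R,9S)-2-acetoxy-8,9-epoxy bicycle with free C4 and C6 hydroxyls (plan numbering) | O[C@H]1C[C@@]2(C)O[C@H]2C[C@]2(C)[C@@H](OC(C)=O)C[C@](O)(C(C)C)[C@@H]12 | intermediate
29 | 3,4-dimethoxybenzoyl chloride | COc1ccc(C(Cl)=O)cc1OC | starting material
30 | CNP0330776.1, (1S,2S,4S,5R,6S,8R,9S)-2-acetoxy-8,9-epoxy-4-hydroxy bicycle with the C6 3,4-dimethoxybenzoate (plan numbering) | COc1ccc(C(=O)O[C@H]2C[C@@]3(C)O[C@H]3C[C@]3(C)[C@@H](OC(C)=O)C[C@](O)(C(C)C)[C@@H]23)cc1OC | target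

**Step count and risks**

Total step count: 24. Longest linear sequence: 24 steps (1 to 30).

Steps most likely to fail:

1. Step 19 (closure of ring A). The strained enolendo closure may be slow. Enolisation toward C5 with loss of the C6 silyloxy group, retro-aldol opening or dehydration of the ketol, and silyl migration to the new tertiary alkoxide may then compete. The fallback sets out from methyl ketone 21 and comes back at ketol 24. With LiN(iPr)2 and TMSCl, 21 (whose only enolisable position is the acetyl methyl group) is converted into the trimethylsilyl enol ether F1. N-Bromosuccinimide at −78 °C gives the bromomethyl ketone F2. Aqueous acetic acid removes the triethylsilyl group to give the bromo hydroxy ketone F3, and Dess–Martin oxidation gives the bromo diketone F4. SmI2 in THF at −78 °C then generates the samarium enolate regiospecifically under neutral conditions and closes ring A in a Reformatsky-type aldol addition to 24.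

2. Step 6 (intermolecular aldol). Facial selectivity at C5 may be poor, or the kinetic C5 configuration may erode through retro-aldol and re-addition. The fallback sets out from ketone 8 and comes back at aldol 10. It replaces the lithium enolate by enamine catalysis: (S)-proline in DMSO at rt with slow addition of excess 9 forms the enamine at the less hindered α-carbon. The catalyst then controls the C5 and C4 configurations in the anti sense already drawn for 10, which matches the substrate bias. No new compound is made.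

3. Step 12 (Baeyer–Villiger oxidation). Oxygen insertion at the hindered ketone may be slower than epoxidation of the vinyl group. The fallback sets out from ketone 15 and comes back at lactone 16. Bromine in CH2Cl2 at −78 °C masks the vinyl group as the dibromide F5 (a mixture at the new CHBr carbon). Peracid oxidation then gives the dibromo lactone F6, and zinc dust in AcOH/THF regenerates the vinyl group to give 16.

Further compounds
F1 | step 19 | ({1-[(1S,6S,7R)-6-[(tert-butyldimethylsilyl)oxy]-1,4-dimethyl-7-[(1S)-2-methyl-1-(triethylsilyloxy)propyl]cyclohept-3-en-1-yl]ethenyl}oxy)trimethylsilane | CC(C)(C)[Si](C)(C)O[C@H]1CC(C)=CC[C@](C)(C(=C)O[Si](C)(C)C)[C@H]1[C@@H](O[Si](CC)(CC)CC)C(C)C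
F2 | step 19 | 2-bromo-1-[(1S,6S,7R)-6-[(tert-butyldimethylsilyl)oxy]-1,4-dimethyl-7-[(1S)-2-methyl-1-(triethylsilyloxy)propyl]cyclohept-3-en-1-yl]ethan-1-one | CC(C)(C)[Si](C)(C)O[C@H]1CC(C)=CC[C@](C)(C(=O)CBr)[C@H]1[C@@H](O[Si](CC)(CC)CC)C(C)C
F3 | step 19 | 2-bromo-1-[(1S,6S,7S)-6-[(tert-butyldimethylsilyl)oxy]-7-[(1S)-1-hydroxy-2-methylpropyl]-1,4-dimethylcyclohept-3-en-1-yl]ethan-1-one | CC(C)(C)[Si](C)(C)O[C@H]1CC(C)=CC[C@](C)(C(=O)CBr)[C@H]1[C@@H](O)C(C)C
F4 | step 19 | 2-bromo-1-[(1S,6S,7R)-6-[(tert-butyldimethylsilyl)oxy]-1,4-dimethyl-7-(2-methylpropanoyl)cyclohept-3-en-1-yl]ethan-1-one | CC(C)(C)[Si](C)(C)O[C@H]1CC(C)=CC[C@](C)(C(=O)CBr)[C@H]1C(=O)C(C)C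
F0 | step 6 | none | none
F5 | step 12 | (2R,4S,5R)-4-[(tert-butyldimethylsilyl)oxy]-2-(1,2-dibromoethyl)-2-methyl-5-[(1S)-2-methyl-1-(triethylsilyloxy)propyl]cyclohexan-1-one | CC(C)(C)[Si](C)(C)O[C@H]1C[C@@](C)(C(Br)CBr)C(=O)C[C@H]1[C@@H](O[Si](CC)(CC)CC)C(C)C
F6 | step 12 | (4R,5S,7S)-5-[(tert-butyldimethylsilyl)oxy]-7-(1,2-dibromoethyl)-7-methyl-4-[(1S)-2-methyl-1-(triethylsilyloxy)propyl]oxepan-2-one | O=C1C[C@@H]([C@@H](O[Si](CC)(CC)CC)C(C)C)[C@@H](O[Si](C)(C)C(C)(C)C)C[C@@](C)(C(Br)CBr)O1
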